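With partner as charged in north, first product has a shorter half-life, 0.082 d, than starting material, 0.12 d, and the decomposition of partner is far slower, with a half-life of 1.7 d.

    partner → decomposed reagent (k1 = 4.74 × 10⁻⁶ s⁻¹)
    partner + first product → double product + released group (k2 = 0.00233 M⁻¹ s⁻¹)
    starting material + partner → first product + released group (k3 = 0.00160 M⁻¹ s⁻¹)

| flask | starting material | partner | time | remark |
|---|---|---|---|---|
| south-west | 14 mM (fed, over 4.0 d) | 3.00 equiv | 20 d | all else is in the flask from the start; the feed brings no volume worth counting |
| north | 14 mM | 3.00 equiv | 20 d | everything together at the start |
| north-east | 14 mM (in portions, 5, over 4.0 d) | 3.00 equiv | 20 d | first portion at the start, last at 4.0 d |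
| east | 14 mM | 3.00 equiv (fed, over 4.0 d) | 20 d | all else is in the flask from the start; the feed brings no volume worth counting |

1. the best flask by amount of first product, in percent of the starting material charged; "all alike" if 1.5 percentage points covers them all (south-west / north / north-east / east / all alike)
2. amount of first product at the end, in percent of the starting material charged, south-west
3. amount of first product at the end, in percent of the starting material charged, north
4. amount of first product at the end, in percent of the starting material charged, north-east
5. amount of first product at the end, in percent of the starting material charged, east

We count turnovers. One turnover is the exposure to partner that lowers starting material by a factor e. All three steps run in proportion to partner, so after n turnovers a flask charged at once holds exp(-n) of its starting material. Its first product is the difference of exp(-n) and exp(-sn), divided by s less one, where s is the selectivity factor, 1.46. Each turnover also costs partner a fixed amount, 0.212 of the charge of starting material. This is the price per turnover, the rate of step 1 over that of step 3 at the start. Partner spent is n times the price, plus what steps 3 and 2 consumed.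

Our table has two rows. At 4 turnovers, starting material stands at 1.83 %, first product at 3.35 %, and partner spent at 2.78 charges. At 5 turnovers, they stand at 0.674 %, 1.32 % and 3.03. The 3.00 equiv charged lies between the rows, so north stops near 4.88 turnovers, with first product at 1.49 %. East feeds the same partner into the same proportional steps, so we give it north's row.

South-west differs, since a parcel fed late meets fewer turnovers. If partner decomposes and also takes two per fed starting material at once, it reaches zero at 3.03 d, before the feed ends at 4.0 d. That estimate, which takes fed starting material as consumed at once, puts 24.3 % of the charge as fed after that time. North-east also adds late, and we expect both to beat north, but we leave their first product unreckoned.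

The forecast named south-west, with 16 % there, 1.5 % in north, 13 % in north-east and 1.5 % in east, holding that “the products depend only on cumulative partner exposure”.

The simulation gives south-west as best, with 15.0 % there, 1.50 % in north, 13.5 % in north-east and 1.50 % in east. North keeps 0.768 % of its starting material, which reads as 4.87 turnovers. At our price that is 1.03 of the charge decomposed, and north's decomposed reagent at 20.0 d stands at 1.03 of it.

Now take a neighbour of north with 5.6 mM of starting material and the same equivalents. The price rises to 0.529. Spending is 2.61 charges at 2 turnovers and 3.41 at 3, so n is 2.49, leaving 8.29 % starting material and 12.3 % first product. That flask ends with 8.59 % and 12.7 %.

All constants belong to no real substance, and the outcome is calculated.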